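Whatever else happens in a closed flask, the starting material charged stays accounted for. What is neither starting material nor target is a missing share, and the oak run shows it at each reading.

- oak: starting material 0.10 M; partner 0.11 M; free catalyst 0.15 mM; temperature 70 °C; the very flask that is asked about, followed so far
- flask: starting material 0.10 M; partner 0.110 M; free catalyst 0.15 mM; temperature 70 °C; time 1.5 h

- oak (time / min: target / %, starting material / %): 8.00: 58.3, 27.3; 12.0: 69.7, 6.4; 20.0: 64.3, 5.5; 30.0: 63.6, 5.8; 50.0: 63.9, 5.5; 90.0: 63.5, 5.4

(scatter of a reading: 0.3 percentage points)

- delta: at 1.5 h add partner, 100% of the amount charged, then wait 1.5 h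
- zeta: change nothing and wait 1.5 h more
- theta: at 1.5 h raise the temperature by 10 K, then wait 1.5 h
- beta: at 1.5 h take out 90% of the target then present, then wait 1.5 h
- gamma: at 1.5 h add free catalyst, 50.0% of the amount charged, then wait 1.5 h

- what is taken out of target is counted as made
- the numbers in the tables scatter with a standard deviation of 0.3 percentage points
- additions bring no volume worth counting
- the earlier runs do not show what temperature does; that part of a forecast is a guess

1. target, in percent of the starting material first charged, at 1.5 h
2. the remedy with the largest gain of target, or "none" below 2 percentage points (delta / zeta / theta / beta / gamma / none)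
3. target present, with what was taken out counted in, in percent of the starting material first charged, after theta
4. target present, with what was taken out counted in, in percent of the starting material first charged, after gamma

Does that share keep growing? From 20.0 min to 90.0 min the oak readings stand still, at a mean target of 63.8% and a mean starting material of 5.55%. We call the split the ratio [missing share]/[target] once the readings stand still: 0.480.

Is this a balance or a dead end? Between 12.0 min and 20.0 min the oak target fell from 69.7% to 64.3%, while starting material moved just from 6.4% to 5.5%. The loss then ended with 63.8% of target present. We read a reversible step at rest, so we take the split for an equilibrium constant, which is thermodynamic control. That rest came within 8.00 min, much shorter than the further 1.5 h, so a disturbed flask should rebalance in the wait.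

What then moves target? Waiting does not, so we expect 63.8% now. Beta takes out 90% of target, and the rest re-divides by the split, for 82.5% counted in, a gain of 19 percentage points. The oak run charged more partner than starting material, yet starting material halts; we bet that partner was lost some other way. Then delta should turn the remaining 5.55% into target and missing share, a gain of 3.8 points, which is less than beta's, and we expect no gain from gamma. So we commit to beta, with 63.8% after gamma, and 63.8% after theta as a plain guess.

The forecast gives 63.8% now, none as the best remedy, 63.7% after theta and 51% after gamma, parting from our reckoning on the remedy and on gamma, and reads “the catalyst has died and that it drives both steps”.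

The flask gives 63.8%, and the best remedy is beta, at 19 points, with 3.8 points for delta, 63.8% after gamma, and 74.6% after theta, more than our guess. The flask's missing share is the isomer of the product, 30.6% at 90.0 min, while partner, the limiting reagent, stands at 0% of its charge. Our split times the flask's 63.8% of target gives 30.6% of isomer.

    catalyst intermediate B ⇌ catalyst intermediate C (K = 1.90, k = 5.30 s⁻¹, Ea = 76.0 kJ mol⁻¹, ΔH = −25.0 kJ mol⁻¹)
    target ⇌ isomer of the product (K = 0.480, k = 0.00160 s⁻¹, Ea = 94.0 kJ mol⁻¹, ΔH = −60.0 kJ mol⁻¹)
    partner → decomposed reagent (k = 4.80 × 10⁻⁴ s⁻¹, Ea = 113 kJ mol⁻¹)
    catalyst intermediate C → free catalyst + target (k = 2.30 s⁻¹, Ea = 87.0 kJ mol⁻¹)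
    partner + free catalyst ⇌ catalyst intermediate A (K = 420 L mol⁻¹, k = 510 L mol⁻¹ s⁻¹, Ea = 37.0 kJ mol⁻¹, ΔH = −14.0 kJ mol⁻¹)
    starting material + catalyst intermediate A → catalyst intermediate B (k = 190 L mol⁻¹ s⁻¹, Ea = 49.0 kJ mol⁻¹)
    (constants at 70 °C)

A neighbouring flask at the same temperature, with 0.044 M of partner, ends with 58.9% of starting material, so its other 41.1% divides by the split into 27.8% of target. Computed, that flask holds 27.8% of target.

(All runs were generated by integration for an exercise; the scatter is artificial.)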